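The dawn run could not show me G at 5.0 h. It is the flask asked about, followed so far, but it stopped at 25.0 min with G at 5%, against a scatter of 1.5 percentage points. The spring run had to carry the time.

| setting | dawn | spring | flask |
|---|---|---|---|
| D | 0.20 M | 0.10 M | 0.20 M |
| Q | 0.30 M | 0.30 M | 0.300 M |
| remark | the very flask that is asked about, followed so far | run made earlier |  |
| time |  |  | 5.0 h |
| volume of the second phase over the first |  |  | 1.0 |

dawn run (percent of the D charged)

| time / min | G / % | D / % |
|---|---|---|
| 1.33 | 0 | 100 |
| 4.00 | 1 | 101 |
| 6.00 | 1 | 98 |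
| 10.0 | 2 | 99 |
| 15.0 | 1 | 99 |
| 20.0 | 3 | 96 |
| 25.0 | 5 | 94 |

spring run (percent of the D charged)

| time / h | G / % | D / % |
|---|---|---|
| 0.417 | 4 | 97 |
| 0.667 | 7 | 92 |
| 1.00 | 11 | 92 |
| 1.33 | 11 | 90 |
| 2.00 | 16 | 78 |
| 3.00 | 22 | 73 |
| 5.00 | 32 | 62 |

(standard deviation of a reading: 1.5 percentage points)

- how much G there is at 5.0 h, in percent of the D charged
- the change that raises the amount of G at 5.0 h, in percent of the D charged most ("none" if none brings more than 2 percentage points) (Saturday's / Tuesday's / none)
- amount of G at 5.0 h, in percent of the D charged, after Saturday's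

- in the second phase: Q; everything else is in the first
- charges count per volume of the first phase; a concentration in a rate is the amount of a species over the volume of its own phase; every rate counts per litre of the first phase
- the earlier runs hold the two phases in the same ratio of volumes as the flask asked about

D was charged below Q, so I treated it as the limiting reagent and wrote its balance as d[D]/dt = −k′[D]. From the last spring reading I took 0.0956 h⁻¹, the pseudo-first-order constant k′, the fraction of D lost per hour.

Did k′ survive the higher [D]? It gave a dawn loss of 3.91% by 25.0 min, and I read 6.00%. That gap lay near the scatter. A transfer-limited rate, fixed in M per hour, would have lowered k′ as [D] rose, so I expected little from Tuesday's.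

How far did Q sag? If each D took one Q, the flask would spend 0.0760 M of its 0.300 M, about a quarter. No run varied Q, so I assumed k′ follows mean [Q]. That gave 0.0891 h⁻¹ and D left at 64.0%. The spring run turned 0.842 of lost D into G, so I reckoned G at 30.3%, and at 49.7% with k′ doubled by Saturday's.

The forecast, a little lower, said 28% (23% to 33%), Saturday's, and 48% (39% to 56%), noting “heavier Q depletion lowers G slightly”.

The flask gave 28.1%. Saturday's gave 47.3%, a gain of 19 points, and Tuesday's gained 0.058 points.

    D + Z ⇌ G (K = 16.0 M⁻¹, k = 0.0150 M⁻¹ min⁻¹)
    Z ⇌ Q, rate k2*([Z] - [Q]/K2) per volume of the first phase (partition coefficient = 1.50, kL = 0.340 min⁻¹)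
    D + G → L (k = 0.00580 M⁻¹ min⁻¹)
    D → E (k = 3.30 × 10⁻⁶ min⁻¹)

In the flask, D stood at 63.0% at 5.00 h, a k′ of 0.0924 h⁻¹ against my 0.0891 h⁻¹. G was then made 3.05 times as fast as it was used up, and its half-life on the path to L, 16 h, was longer than the time 5.0 h; L held 8.89%.

With 0.34 M of D, k′ became 0.0801 h⁻¹, giving D 67.0% and G 27.8%. That flask computed D 63.2%, G 23.3% and L 13.4%.

Readings and results stem from a simulated flask with made-up constants, noise included.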